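## Structural features

The target is a flavonol: benzene ring A is fused to a 4-pyranone ring C (O1, C2, C3, C4, C4a, C8a), and a 3,4,5-trimethoxyphenyl ring B is bonded to C2 by a single C–C bond. Ring A carries oxygen on four neighbouring carbons: a free hydroxyl at C5, methoxyls at C7 and C8, and the ring oxygen O1 at C8a; only C6 bears hydrogen. Ring C carries a hydroxyl at C3 next to the C4 carbonyl. There is no stereocenter, so no configuration has to be set and no stereocenters stand next to each other. The fragile part is the 3-hydroxy-4-pyranone: its anion is cleaved by oxygen in base, C2 is open to nucleophiles, and all five methyl ethers must survive every step. The real difficulty is regiochemical. C4a has two ortho oxygens; the one next to the C8 methoxyl must become O1 and the other must end as the free C5 hydroxyl, otherwise the 5,6,7-oxygenated isomer results. C3 must also be oxygenated without touching the electron-rich arenes. The key step exploits this: in an aryl alkynyl ketone the C8a oxygen is a nucleophilic methyl ether, the C5 oxygen is an inert sulfonate, and the two alkyne carbons become C2 and C3, so closing ring C through O1–C2 places iodine on C3 as the handle for the hydroxyl.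

## Logic of the disconnections

13 to 12: the O–S bond between the C5 oxygen and a sulfonyl group is cut (a protecting-group disconnection, no skeletal bond). The C5 oxygen must be non-nucleophilic during ring closure and inert to organometallic reagents, and a sulfonate does both. The gain is that two free hydroxyls are told apart from five methoxyls without any selective methylation or demethylation. The demand is an S–O cleavage by hydroxide that spares ring C, so oxygen and methanol are excluded and the step comes last.

12 to 9: the C3–O bond is traced back to a C3–I bond, passing through 10 and 11 in the forward direction. C3 is the α-carbon of the enone and is best functionalized at a position already marked when ring C is made. The gain is that the hydroxyl comes from a halogen that costs no extra step. The demand is a halogen–metal exchange faster than addition to the C4 carbonyl or attack on the sulfonate, and trapping of the C3 carbanion before ring C can fragment.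

9 to 7: the O1–C2 and C3–I bonds are cut, through 8 in the forward direction. This removes ring C and leaves two arenes joined by a three-carbon ynone. The demand on the forward step is threefold: only one ortho oxygen of 7 may act as nucleophile, closure must be 6-endo, and the arenes must not be iodinated.

7 to 6 to 3 plus 4: after adjusting the oxidation level, the bond between the carbonyl carbon (future C4) and the alkyne carbon (future C3) is cut, with 5 as the nucleophile. This is the most convergent cut, since it divides the molecule into its two aromatic halves. The demand is that the acetylide adds to a hindered aldehyde faster than it attacks the sulfonate, and that the easily ionized carbinol is oxidized under neutral conditions.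

3 to 2 to 1: the O–S bond of the sulfonate and the bond between the formyl carbon and the ring (future C4–C4a) are cut. Both ortho positions of 1 are equivalent, so formylation has only one outcome. The two oxygens ortho to C4a are then different by origin: the former phenol is sulfonylated and ends as O5, and its counterpart is a methyl ether and ends as O1. The demand is mono-formylation and complete sulfonylation of a hydrogen-bonded phenol.

## Other disconnections considered

Alternative 1: The cuts are C4a–C4 and C4–C3; ring C is opened to a 1,3-diketone and the C4 carbon comes from CO.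
- Forward step: 1-iodo-2,3,4,6-tetramethoxybenzene A1 (two steps from 1), CO and the enolate of 2-(benzyloxy)-1-(3,4,5-trimethoxyphenyl)ethan-1-one A2 would be joined by the zerovalent palladium complex Pd(dba)2 with Xantphos. Oxidative addition, CO insertion and C-acylation of the enolate would give diketone A3. Demethylative cyclodehydration and debenzylation would follow.
- In favour: it is convergent and uses three simple components. The C3 oxygen is present from the start, which is better than the chosen plan. No electrophilic halogen meets the electron-rich arenes, which is also better. The step count is equal or one lower.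
- Against: the aroyl–palladium species from A1 has two ortho methoxyls and the α-benzyloxy enolate is hindered. O-acylation, non-carbonylative arylation and retro-Claisen cleavage of A3 would compete.
- Decisive point: A3 has two methoxyls ortho to the ketone and nothing distinguishes them. Closure through the wrong oxygen would give the 5,6,7-oxygenated isomer A4, and acid allows Wessely–Moser equilibration.
- Comparison: the chosen plan fixes which oxygen becomes O1 at the stage of 2; this alternative leaves the central regiochemical problem to a late, unselective step.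

Alternative 2: The cut is C4a–C5; ring A is dismantled and rings B and C pre-exist as pyranone A5.
- Forward step: A5, metalated next to its ring oxygen, would add to the ketone carbonyl of 3-methoxycyclobut-3-ene-1,2-dione A6 to give hydroxycyclobutenone A7. Heating would open the four-membered ring to a dienylketene, which closes by 6π-electrocyclization onto the neighbouring pyranone carbon and tautomerizes to hydroquinone A8. Methylation of the non-chelated C8 hydroxyl and removal of the methoxymethyl group would give 13.
- In favour: the ring A oxygen pattern is written into A6 and A7, so regiocontrol is equal to the chosen plan. The C3 oxygen is carried from the start, which is better. The key step is thermal and needs no electrophile or metal, which is better for chemoselectivity. Two steps follow the key step, which is equal.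
- Against: A5 would need its own multistep synthesis. Metalation of a 4-pyranone competes with addition to it and ring opening. A6 must be made from a squaric acid derivative. A8 is an air-sensitive hydroquinone whose two hydroxyls differ only by chelation.
- Comparison: elegant in mechanism, but clearly longer than seven steps.

Alternative 3: The cut is C4–C4a; the O1–C2 bond already exists as an aryl vinyl ether.
- Forward step: acid A10, built from phenol A9, would be activated by (CF3CO)2O as the mixed anhydride. Its acylium-type carbon would attack the only free ortho carbon of the aryloxy ring (intramolecular Friedel–Crafts acylation) to give A11. One hydrogenolysis would remove both benzyl groups and give 13.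
- In favour: O1 is attached before closure and the other ortho position of A9 is blocked, so only one ring closure is possible; this is equal to the chosen plan. The C3 oxygen is present from the start and one step follows the key step instead of two, which is better. The acylation site is strongly activated.
- Against: A9 is an unsymmetrical tetraoxygenated benzene that cannot be reached from 1 by a selective demethylation. A10 is a tetrasubstituted enol ether that must have carboxyl and aryloxy cis (the E isomer). Conjugate addition of a phenol to an arylpropiolate does not install the C2 alkoxy group, so A10 needs a less established construction with uncertain geometry. The acidic anhydride medium also exposes ring B and the benzyl ethers.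
- Comparison: the end game is better, but the difficulty is moved into two precursors, and the overall count would exceed seven steps.

Key step: step 5

Remarks on the chemistry:
- The ynone and the iodoflavone were checked atom by atom against the flavone numbering (aldehyde carbon of 2 = C4, sulfonylated oxygen = O5, the methoxyl on the other ortho carbon = O1). They are consistent and no structural correction is needed.
- The C5 oxygen is carried as a 4-methylbenzenesulfonate instead of a methanesulfonate. It has no acidic hydrogens next to sulfur, so the acetylide and iPrMgCl·LiCl cannot trigger sulfene elimination. The skeletons of 7 and 9, the bonds formed in step 5 and the ring it closes are unchanged.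
- Compounds 1 and 4 are assumed to be purchased.

## Route

Step 1
Reactants: 1 3,4,5-trimethoxyphenol
Product: 2 6-hydroxy-2,3,4-trimethoxybenzaldehyde
Conditions: MgCl2 (anhydrous), Et3N, (CH2O)n, MeCN, reflux; then 1 M HCl
Reagents that add atoms: paraformaldehyde (formaldehyde unit), C=O
Why: Casnati–Skattebøl ortho-formylation: the magnesium phenoxide delivers formaldehyde to the ortho carbon through a chelate, and the resulting benzylic alkoxide is oxidized by hydride transfer to a second formaldehyde. Both ortho positions of 1 are equivalent, so only one aldehyde can form.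

Step 2
Reactants: 2 6-hydroxy-2,3,4-trimethoxybenzaldehyde
Product: 3 2-formyl-3,4,5-trimethoxyphenyl 4-methylbenzenesulfonate
Conditions: TsCl, Et3N, DMAP (cat.), CH2Cl2, 0 °C → rt
Reagents that add atoms: p-toluenesulfonyl chloride, Cc1ccc(cc1)S(=O)(=O)Cl
Why: O-sulfonylation of a phenol via the N-sulfonylpyridinium ion; DMAP overcomes the hydrogen bond to the aldehyde. This oxygen becomes non-nucleophilic and the two oxygens ortho to the future C4a are now different.

Step 3
Reactants: 4 5-ethynyl-1,2,3-trimethoxybenzene; 3 2-formyl-3,4,5-trimethoxyphenyl 4-methylbenzenesulfonate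
Product: 6 racemic 2-[1-hydroxy-3-(3,4,5-trimethoxyphenyl)prop-2-yn-1-yl]-3,4,5-trimethoxyphenyl 4-methylbenzenesulfonate, via lithium arylacetylide 5 (not isolated)
Conditions: 4 (1.2 equiv), n-BuLi (1.1 equiv), THF, −78 °C; then 3, −78 °C; sat. aq. NH4Cl at −78 °C
Reagents that add atoms: none
Why: 1,2-addition of a lithium acetylide to an aldehyde; the carbinol stereocenter forms as a racemate and is removed in step 4. The tosylate has no acidic α-hydrogens, and sulfonyl transfer to the neighbouring alkoxide would need a six-membered transition state that cannot reach the in-line geometry at sulfur.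

Step 4
Reactants: 6 racemic 2-[1-hydroxy-3-(3,4,5-trimethoxyphenyl)prop-2-yn-1-yl]-3,4,5-trimethoxyphenyl 4-methylbenzenesulfonate
Product: 7 3,4,5-trimethoxy-2-[3-(3,4,5-trimethoxyphenyl)prop-2-ynoyl]phenyl 4-methylbenzenesulfonate
Conditions: activated MnO2 (excess), CH2Cl2, rt
Reagents that add atoms: none
Why: MnO2 oxidation of a benzylic and propargylic alcohol to the ynone. The neutral heterogeneous conditions avoid ionization of the electron-rich carbinol and leave the sulfonate and methyl ethers untouched.

Step 5
Reactants: 7 3,4,5-trimethoxy-2-[3-(3,4,5-trimethoxyphenyl)prop-2-ynoyl]phenyl 4-methylbenzenesulfonate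
Product: 9 3-iodo-7,8-dimethoxy-4-oxo-2-(3,4,5-trimethoxyphenyl)-4H-chromen-5-yl 4-methylbenzenesulfonate, via 3-iodo-1-methylchromen-1-ium chloride 8 (not isolated)
Conditions: ICl (1.1 equiv, 1 M in CH2Cl2), CH2Cl2, −78 °C, dark; aq. Na2S2O3 quench at −78 °C
Reagents that add atoms: iodine monochloride, ClI
Why: ICl delivers I+ to the triple bond of 7, giving an iodonium ion whose positive charge lies mainly on the alkyne carbon that carries ring B (the β-carbon of the ynone). The ether oxygen of the methoxyl ortho to the ketone, the future O1, attacks that carbon anti to iodine; this forms O1–C2, closes ring C in the 6-endo-dig mode and leaves iodine on C3 in oxonium salt 8. Chloride then removes the O-methyl group of 8 by SN2 attack, releasing chloromethane and the neutral 4-pyranone 9. The closest known reaction type is the ICl-induced demethylative cyclization of 2-methoxyaryl alkynyl ketones to 3-iodochromones and 3-iodoflavones. No stereocenter is formed. The choice between the two oxygens ortho to the acyl group is made by the substrate: the sulfonate oxygen is too electron-poor to attack, so only the methoxyl next to the future C8 methoxyl can become O1. The endo mode is secured by the polarization of the ynone and aryl stabilization at the β-carbon, whereas 5-exo attack at the α-carbon would place charge next to the carbonyl. Iodination of ring B or of C6 of ring A, a slower bimolecular reaction on arenes deactivated by the ynone and the sulfonate, is held back by −78 °C, a near-stoichiometric charge of ICl and a cold reductive quench.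

Step 6
Reactants: 9 3-iodo-7,8-dimethoxy-4-oxo-2-(3,4,5-trimethoxyphenyl)-4H-chromen-5-yl 4-methylbenzenesulfonate
Product: 12 3-hydroxy-7,8-dimethoxy-4-oxo-2-(3,4,5-trimethoxyphenyl)-4H-chromen-5-yl 4-methylbenzenesulfonate, via 3-chloromagnesio flavone tosylate 10 (not isolated), via dimethyl flavon-3-ylboronate 11 (not isolated)
Conditions: iPrMgCl·LiCl (1.1 equiv), THF, −78 °C; B(OMe)3 (2 equiv), −78 → 0 °C; AcOH, 30% aq. H2O2, 0 °C → rt
Reagents that add atoms: hydrogen peroxide, OO
Why: Iodine–magnesium exchange at the alkenyl iodide next to the carbonyl is fast at low temperature and gives 10; B(OMe)3 converts it to boronate 11, and peroxide oxidation (1,2-shift of C3 from boron to oxygen) gives the enol. The borate and acidic peroxide sequence is the one established for turning 3-metalated flavones into flavonols, and the acidic oxidation leaves the tosylate in place.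

Step 7
Reactants: 12 3-hydroxy-7,8-dimethoxy-4-oxo-2-(3,4,5-trimethoxyphenyl)-4H-chromen-5-yl 4-methylbenzenesulfonate
Product: 13 3,5-dihydroxy-7,8-dimethoxy-2-(3,4,5-trimethoxyphenyl)-4H-chromen-4-one
Conditions: 2 M aq. NaOH, 1,4-dioxane, degassed, Ar, 60 °C; then 1 M HCl
Reagents that add atoms: none
Why: Hydroxide attacks the sulfonyl sulfur and releases the C5 phenoxide, a good leaving group because it is conjugated with the C4 carbonyl. The flavonolate formed first makes ring C electron-rich and resistant to hydroxide at C2; excluding oxygen prevents oxidative cleavage, and the absence of methanol avoids forming methyl tosylate.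

## Compound list

1 | 3,4,5-trimethoxyphenol | COc1cc(O)cc(OC)c1OC | starting material
2 | 6-hydroxy-2,3,4-trimethoxybenzaldehyde | O=Cc1c(O)cc(OC)c(OC)c1OC | intermediate
3 | 2-formyl-3,4,5-trimethoxyphenyl 4-methylbenzenesulfonate | O=Cc1c(OS(=O)(=O)c2ccc(C)cc2)cc(OC)c(OC)c1OC | intermediate
4 | 5-ethynyl-1,2,3-trimethoxybenzene | COc1cc(C#C)cc(OC)c1OC | starting material
5 | lithium (3,4,5-trimethoxyphenyl)acetylide | [Li+].[C-]#Cc1cc(OC)c(OC)c(OC)c1 | intermediate (not isolated)
6 | 2-[1-hydroxy-3-(3,4,5-trimethoxyphenyl)prop-2-yn-1-yl]-3,4,5-trimethoxyphenyl 4-methylbenzenesulfonate (racemic) | COc1cc(C#CC(O)c2c(OS(=O)(=O)c3ccc(C)cc3)cc(OC)c(OC)c2OC)cc(OC)c1OC | intermediate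
7 | 3,4,5-trimethoxy-2-[3-(3,4,5-trimethoxyphenyl)prop-2-ynoyl]phenyl 4-methylbenzenesulfonate | COc1cc(C#CC(=O)c2c(OS(=O)(=O)c3ccc(C)cc3)cc(OC)c(OC)c2OC)cc(OC)c1OC | intermediate
8 | 3-iodo-7,8-dimethoxy-1-methyl-5-[(4-methylbenzenesulfonyl)oxy]-4-oxo-2-(3,4,5-trimethoxyphenyl)-4H-chromen-1-ium chloride | C[O+]1C(c2cc(OC)c(OC)c(OC)c2)=C(I)C(=O)c2c(OS(=O)(=O)c3ccc(C)cc3)cc(OC)c(OC)c21.[Cl-] | intermediate (not isolated)
9 | 3-iodo-7,8-dimethoxy-4-oxo-2-(3,4,5-trimethoxyphenyl)-4H-chromen-5-yl 4-methylbenzenesulfonate | O=c1c(I)c(-c2cc(OC)c(OC)c(OC)c2)oc2c(OC)c(OC)cc(OS(=O)(=O)c3ccc(C)cc3)c12 | intermediate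
10 | chlorido{7,8-dimethoxy-5-[(4-methylbenzenesulfonyl)oxy]-4-oxo-2-(3,4,5-trimethoxyphenyl)-4H-chromen-3-yl}magnesium (LiCl complex) | Cl[Mg]c1c(-c2cc(OC)c(OC)c(OC)c2)oc2c(OC)c(OC)cc(OS(=O)(=O)c3ccc(C)cc3)c2c1=O | intermediate (not isolated)
11 | dimethyl {7,8-dimethoxy-5-[(4-methylbenzenesulfonyl)oxy]-4-oxo-2-(3,4,5-trimethoxyphenyl)-4H-chromen-3-yl}boronate | COB(OC)c1c(-c2cc(OC)c(OC)c(OC)c2)oc2c(OC)c(OC)cc(OS(=O)(=O)c3ccc(C)cc3)c2c1=O | intermediate (not isolated)
12 | 3-hydroxy-7,8-dimethoxy-4-oxo-2-(3,4,5-trimethoxyphenyl)-4H-chromen-5-yl 4-methylbenzenesulfonate | O=c1c(O)c(-c2cc(OC)c(OC)c(OC)c2)oc2c(OC)c(OC)cc(OS(=O)(=O)c3ccc(C)cc3)c12 | intermediate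
13 | 3,5-dihydroxy-7,8-dimethoxy-2-(3,4,5-trimethoxyphenyl)-4H-chromen-4-one (3,5-dihydroxy-7,8,3',4',5'-pentamethoxyflavone) | COc1cc(-c2oc3c(OC)c(OC)cc(O)c3c(=O)c2O)cc(OC)c1OC | target

## Step count and risks

Total step count: 7. Longest linear sequence: 7 steps (1 to 13; 4 is purchased and enters in step 3).

Least certain steps:

Step 5 (key step). The most likely failure is electrophilic iodination of ring B or of C6 of ring A, or plain anti-addition of ICl across the triple bond if the hindered methoxyl attacks slowly. The fallback separates ring closure from C3 functionalization. From 7, BCl3 (CH2Cl2, −78 → 0 °C) should remove, by chelation, only the methoxyl ortho to the ketone and give 3-hydroxy-4,5-dimethoxy-2-[3-(3,4,5-trimethoxyphenyl)prop-2-ynoyl]phenyl 4-methylbenzenesulfonate F1. Base-mediated 6-endo-dig oxa-Michael closure (K2CO3, acetone, rt) should give 7,8-dimethoxy-4-oxo-2-(3,4,5-trimethoxyphenyl)-4H-chromen-5-yl 4-methylbenzenesulfonate F2. Deprotonation of F2 at C3 with LiN(iPr)2 (THF, −78 °C), B(OMe)3 and AcOH/H2O2, the established flavone-to-flavonol sequence, would rejoin the route at 12.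

Step 6. The risks are fragmentation of the 3-magnesiated flavone (β-elimination of the C8a phenoxide, reopening ring C), addition of iPrMgCl to C4 or to sulfonyl sulfur, and slow borate formation at the hindered C3 with loss of iodine to protonation. The fallback replaces the carbanion by palladium catalysis. From 9, Miyaura borylation (Pd(dppf)Cl2, B2pin2, KOAc, dioxane, 80 °C) should give 7,8-dimethoxy-4-oxo-3-(4,4,5,5-tetramethyl-1,3,2-dioxaborolan-2-yl)-2-(3,4,5-trimethoxyphenyl)-4H-chromen-5-yl 4-methylbenzenesulfonate F3. Oxidation of F3 with NaBO3·4H2O (THF/H2O, rt) would rejoin the route at 12.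

Step 7. The risk is slow S–O cleavage at the hindered, electron-rich C5 position, forcing long exposure of the flavonolate to hot alkali, with oxidative cleavage or hydroxide opening of ring C. The fallback changes the masking group to one that leaves at room temperature. From 2, Tf2O/pyridine (CH2Cl2, 0 °C) would give 2-formyl-3,4,5-trimethoxyphenyl trifluoromethanesulfonate F4. The operations of steps 3 to 6 would then give in turn:
- racemic 2-[1-hydroxy-3-(3,4,5-trimethoxyphenyl)prop-2-yn-1-yl]-3,4,5-trimethoxyphenyl trifluoromethanesulfonate F5;
- 3,4,5-trimethoxy-2-[3-(3,4,5-trimethoxyphenyl)prop-2-ynoyl]phenyl trifluoromethanesulfonate F6;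
- 3-iodo-7,8-dimethoxy-4-oxo-2-(3,4,5-trimethoxyphenyl)-4H-chromen-5-yl trifluoromethanesulfonate F7;
- 3-hydroxy-7,8-dimethoxy-4-oxo-2-(3,4,5-trimethoxyphenyl)-4H-chromen-5-yl trifluoromethanesulfonate F8.

Cleavage of F8 with Et4NOH (aq. dioxane, rt, Ar) would rejoin the route at 13.

Step 3. The risks are incomplete addition to the doubly ortho-substituted aldehyde, attack of the acetylide or of the product alkoxide on the sulfonate if the mixture warms, and ionization of the electron-rich carbinol on work-up. The fallback uses an acyl electrophile and no organolithium. From 3, Pinnick oxidation (NaClO2, NaH2PO4, 2-methyl-2-butene, t-BuOH/H2O) would give 2,3,4-trimethoxy-6-[(4-methylbenzenesulfonyl)oxy]benzoic acid F9. Oxalyl chloride with catalytic DMF would give 2,3,4-trimethoxy-6-[(4-methylbenzenesulfonyl)oxy]benzoyl chloride F10. Acyl Sonogashira coupling of F10 with 4 (Pd(PPh3)2Cl2, CuI, Et3N, THF, rt) would rejoin the route at 7 and bypass 6.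

## Further compounds

F1 | step 5 | 3-hydroxy-4,5-dimethoxy-2-[3-(3,4,5-trimethoxyphenyl)prop-2-ynoyl]phenyl 4-methylbenzenesulfonate | COc1cc(C#CC(=O)c2c(OS(=O)(=O)c3ccc(C)cc3)cc(OC)c(OC)c2O)cc(OC)c1OC
F2 | step 5 | 7,8-dimethoxy-4-oxo-2-(3,4,5-trimethoxyphenyl)-4H-chromen-5-yl 4-methylbenzenesulfonate | O=c1cc(-c2cc(OC)c(OC)c(OC)c2)oc2c(OC)c(OC)cc(OS(=O)(=O)c3ccc(C)cc3)c12
F3 | step 6 | 7,8-dimethoxy-4-oxo-3-(4,4,5,5-tetramethyl-1,3,2-dioxaborolan-2-yl)-2-(3,4,5-trimethoxyphenyl)-4H-chromen-5-yl 4-methylbenzenesulfonate | CC1(C)OB(OC1(C)C)c1c(-c2cc(OC)c(OC)c(OC)c2)oc2c(OC)c(OC)cc(OS(=O)(=O)c3ccc(C)cc3)c2c1=O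
F4 | step 7 | 2-formyl-3,4,5-trimethoxyphenyl trifluoromethanesulfonate | O=Cc1c(OS(=O)(=O)C(F)(F)F)cc(OC)c(OC)c1OC
F5 | step 7 | 2-[1-hydroxy-3-(3,4,5-trimethoxyphenyl)prop-2-yn-1-yl]-3,4,5-trimethoxyphenyl trifluoromethanesulfonate (racemic) | COc1cc(C#CC(O)c2c(OS(=O)(=O)C(F)(F)F)cc(OC)c(OC)c2OC)cc(OC)c1OC
F6 | step 7 | 3,4,5-trimethoxy-2-[3-(3,4,5-trimethoxyphenyl)prop-2-ynoyl]phenyl trifluoromethanesulfonate | COc1cc(C#CC(=O)c2c(OS(=O)(=O)C(F)(F)F)cc(OC)c(OC)c2OC)cc(OC)c1OC
F7 | step 7 | 3-iodo-7,8-dimethoxy-4-oxo-2-(3,4,5-trimethoxyphenyl)-4H-chromen-5-yl trifluoromethanesulfonate | O=c1c(I)c(-c2cc(OC)c(OC)c(OC)c2)oc2c(OC)c(OC)cc(OS(=O)(=O)C(F)(F)F)c12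
F8 | step 7 | 3-hydroxy-7,8-dimethoxy-4-oxo-2-(3,4,5-trimethoxyphenyl)-4H-chromen-5-yl trifluoromethanesulfonate | O=c1c(O)c(-c2cc(OC)c(OC)c(OC)c2)oc2c(OC)c(OC)cc(OS(=O)(=O)C(F)(F)F)c12
F9 | step 3 | 2,3,4-trimethoxy-6-[(4-methylbenzenesulfonyl)oxy]benzoic acid | OC(=O)c1c(OS(=O)(=O)c2ccc(C)cc2)cc(OC)c(OC)c1OC
F10 | step 3 | 2,3,4-trimethoxy-6-[(4-methylbenzenesulfonyl)oxy]benzoyl chloride | ClC(=O)c1c(OS(=O)(=O)c2ccc(C)cc2)cc(OC)c(OC)c1OC
A1 | alternative 1 | 1-iodo-2,3,4,6-tetramethoxybenzene | COc1cc(OC)c(I)c(OC)c1OC
A2 | alternative 1 | 2-(benzyloxy)-1-(3,4,5-trimethoxyphenyl)ethan-1-one | COc1cc(C(=O)COCc2ccccc2)cc(OC)c1OC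
A3 | alternative 1 | 2-(benzyloxy)-1-(2,3,4,6-tetramethoxyphenyl)-3-(3,4,5-trimethoxyphenyl)propane-1,3-dione (racemic, enolizable) | COc1cc(OC)c(C(=O)C(OCc2ccccc2)C(=O)c2cc(OC)c(OC)c(OC)c2)c(OC)c1OC
A4 | alternative 1 | 3-(benzyloxy)-5-hydroxy-6,7-dimethoxy-2-(3,4,5-trimethoxyphenyl)-4H-chromen-4-one | O=c1c(OCc2ccccc2)c(-c2cc(OC)c(OC)c(OC)c2)oc2cc(OC)c(OC)c(O)c12
A5 | alternative 2 | 3-(methoxymethoxy)-2-(3,4,5-trimethoxyphenyl)-4H-pyran-4-one | COCOc1c(-c2cc(OC)c(OC)c(OC)c2)occc1=O
A6 | alternative 2 | 3-methoxycyclobut-3-ene-1,2-dione | COC1=CC(=O)C1=O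
A7 | alternative 2 | 4-hydroxy-3-methoxy-4-[5-(methoxymethoxy)-4-oxo-6-(3,4,5-trimethoxyphenyl)-4H-pyran-2-yl]cyclobut-2-en-1-one (racemic) | COCOc1c(-c2cc(OC)c(OC)c(OC)c2)oc(C2(O)C(OC)=CC2=O)cc1=O
A8 | alternative 2 | 5,8-dihydroxy-7-methoxy-3-(methoxymethoxy)-2-(3,4,5-trimethoxyphenyl)-4H-chromen-4-one | O=c1c(OCOC)c(-c2cc(OC)c(OC)c(OC)c2)oc2c(O)c(OC)cc(O)c12
A9 | alternative 3 | 5-(benzyloxy)-2,3-dimethoxyphenol | COc1cc(OCc2ccccc2)cc(O)c1OC
A10 | alternative 3 | (E)-2-(benzyloxy)-3-[5-(benzyloxy)-2,3-dimethoxyphenoxy]-3-(3,4,5-trimethoxyphenyl)prop-2-enoic acid | OC(=O)/C(OCc1ccccc1)=C(\Oc1cc(OCc2ccccc2)cc(OC)c1OC)c1cc(OC)c(OC)c(OC)c1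
A11 | alternative 3 | 3,5-bis(benzyloxy)-7,8-dimethoxy-2-(3,4,5-trimethoxyphenyl)-4H-chromen-4-one | O=c1c(OCc2ccccc2)c(-c2cc(OC)c(OC)c(OC)c2)oc2c(OC)c(OC)cc(OCc3ccccc3)c12
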